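**Remark on numbering and assignment.** Cembrane numbering is used throughout. C1 and C2 are the ring-fusion atoms (C1 sp2, C2 the O–CH), the dihydrofuran is O–C2–C1=C15–C16, C17 is the CH2OAc carbon on C15, C3=C4 and C11=C12 are the E-trisubstituted alkenes, and C7–C8 is the epoxide. Read from the SMILES, the target is (2R,7R,8R,3E,11E). Compound numbers are those of the steps and of the list after step 15.

## The problem

Lobophynin B is a 14-membered carbocycle fused along C1–C2 to a 2,5-dihydrofuran (O–C2–C1=C15–C16). The C1=C15 alkene is tetrasubstituted and all four of its allylic carbons (C2, C14, C16, C17) are functionalised. The macrocycle has to be closed within a chain that already holds two E-trisubstituted alkenes and a trisubstituted epoxide, and every possible closure site is vinylic or allylic. C2 is doubly allylic and α-oxygenated, so it loses configuration on any ionisation. The C7/C8 epoxide lies five bonds away from C2 across the ring, so neither element can be relied on to control the other; each must be set by a reagent. The C7=C8 alkene must also be told apart from two other trisubstituted alkenes. The epoxide rules out strong acids, Lewis acids and hard nucleophiles late in the route, and the allylic acetate rules out Pd(0) and strong base once it is in place. The feature that opens the problem is at C15 of the dihydrofuran: it carries two oxygenated methylene groups, ring C16 and exocyclic C17, which differ only in what their oxygen is bonded to. As long as both are plain CH2–O arms, C1=C15 has no E/Z geometry, and C1 can be built by two successive C–C bond formations on a C2v-symmetric gem-dibromo-olefin.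

## Retrosynthesis

**21 ⇒ 18.** The O–C16 bond and the acetate on C17 are both cut, which gives triol 18 with two identical CH2OH arms on C15. Cutting here, and not at C2–O, leaves the C2–O bond untouched, so the labile centre is never a leaving-group carbon. In the forward direction both arms are activated alike. The C2 hydroxyl can reach only the arm cis to it and closes the ring; acetate takes the other arm. No selectivity between the arms is needed.

**18 ⇒ 17 ⇒ 15 (through 16).** The C1–C14 bond is cut. This is the macrocyclisation and the key step: a C(sp3)–C(sp2) Suzuki–Miyaura coupling between the C14 borane 16 and the C1 bromide. Compared with C1–C2 (carbonyl addition, which would create C2 during ring closure without control), C2–C3, or C13–C14 (allyl–allyl coupling with regiochemical ambiguity), this cut forms no stereocentre and touches no allylic position. The tetrasubstituted alkene is present before the step and is not made by a C=C-forming reaction. The precursor 15 is acyclic apart from the epoxide.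

**15 ⇒ 14 ⇒ 13 ⇒ 12 ⇒ 10 + 7.** The C1–C2 bond is cut. The first bromine of dibromo-olefin 10 is exchanged and the resulting carbenoid 11 adds to enal 7. The two bromines are equivalent, so no geometry can be lost. The C2 centre is then set by oxidation to dienone 13 and catalyst-controlled reduction to 14. The bromine that serves the later coupling also makes the C1 side of the ketone much bulkier than the C3 side, which is what the reduction needs. This cut divides the molecule into a C5 linchpin and a C16 chain.

**10 ⇒ 9 ⇒ 8.** The C1=C15 double bond is traced to the carbonyl of protected dihydroxyacetone 9 by gem-dibromo-olefination. Ketone 9 comes from dihydroxyacetone dimer 8 in one step. All five carbons of C1, C15, C16 and C17 arrive with both oxygens in place.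

**7 ⇒ 6 ⇒ 5 ⇒ 4 ⇒ 3 ⇒ 2 ⇒ 1.** The chain is (2E,6E)-farnesyl acetate 1, which already contains C2–C13, the three methyl groups and both E-alkenes. Only C14 is added, by Wittig methylenation of the C13 aldehyde obtained by allylic oxidation of the terminal (E)-methyl group. The epoxide is introduced at the stage of 3, where C3=C4 is deactivated by the allylic acetate and C11=C12 by the conjugated aldehyde. The alternative of assembling the chain from two C10/C5 pieces with a Sharpless epoxidation would cost more steps.

## Roads not taken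

**Alternative 1:** the obvious route cuts the ring ether at the lactone oxidation level. The key intermediate is the macrocyclic butenolide A1 (C16 as lactone carbonyl, C17 as CH2OTBS), closed by an intramolecular olefination or Nozaki–Hiyama–Kishi reaction. Reduction would give ene-diol A2, followed by cyclodehydration, desilylation and acetylation. The chosen plan is better for three reasons. The butenolide distinguishes C16 from C17 from the start, so the tetrasubstituted alkene must be made with defined geometry. The C2–H of A1 is the γ-hydrogen of a butenolide and is also allylic, so it is prone to epimerisation through the 2-oxyfuran. Converting lactone to ether costs extra redox and cyclisation steps through a lactol level that aromatises easily to a furan.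

**Alternative 2:** cut C1–C2 by a [2,3]-Wittig ring contraction of the 17-membered propargyl allyl ether A3. This would give the macrocyclic α-allenol A4, which a Pd(II)-mediated oxycarbonylation would convert into the dihydrofuran ester A5; reduction and acetylation would follow. The step is attractive because it contracts the ring and forms C1–C2 at once. However, the propargylic C16–H is more acidic than the allylic C2–H that must be removed, which favours the wrong rearrangement. The C2 configuration would rest on a chiral base or on the remote epoxide. C17 would have to be added after ring formation by a carbonylation on a polyene epoxide. The chosen plan brings C17 in with the linchpin and sets C2 on an acyclic ketone.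

**Alternative 3:** make C1=C15 last by ring-closing metathesis. The macrocyclic 1-methylene allylic alcohol A6 (from a Nozaki–Hiyama–Kishi closure of a 2-bromo-1-alkene onto the C2 aldehyde) would be etherified to the 2-(acetoxymethyl)allyl ether A7, and metathesis of the two 1,1-disubstituted alkenes would close the dihydrofuran. That metathesis would have to form a tetrasubstituted alkene flanked by three allylic oxygens in the presence of two trisubstituted ring alkenes. The hindered bis-allylic alkoxide would have to be alkylated, and C2 would again be created in the macrocyclisation. In the chosen plan the tetrasubstituted alkene exists from step 8 and only σ-bonds are made at C1.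

Key step: step 13

## Steps

Step 1
Reactants: 1 (2E,6E)-farnesyl acetate
Product: 2 (2E,6E,10E)-12-hydroxy-3,7,11-trimethyldodeca-2,6,10-trien-1-yl acetate
Conditions: SeO2 (cat.), t-BuOOH, salicylic acid (cat.), CH2Cl2, 0 °C → rt
Reagents that add atoms: tert-butyl hydroperoxide, CC(C)(C)OO (oxygen, relayed by catalytic SeO2)
Why: Sharpless–Umbreit catalytic SeO2 allylic oxidation (ene reaction, then [2,3]-shift) attacks the (E)-methyl group of the most electron-rich terminal alkene; C2=C3 is deactivated by the allylic acetate, and the (E)-CH2OH geometry follows from the [2,3] transition state.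

Step 2
Reactants: 2 (2E,6E,10E)-12-hydroxy-3,7,11-trimethyldodeca-2,6,10-trien-1-yl acetate
Product: 3 (2E,6E,10E)-3,7,11-trimethyl-12-oxododeca-2,6,10-trien-1-yl acetate
Conditions: activated MnO2, CH2Cl2, rt
Reagents that add atoms: none
Why: MnO2 oxidises only the allylic alcohol to the (E)-enal and also converges any enal already formed in step 1; the enal is the Wittig acceptor of step 4 and switches off C10=C11 for step 3.

Step 3
Reactants: 3 (2E,6E,10E)-3,7,11-trimethyl-12-oxododeca-2,6,10-trien-1-yl acetate
Product: 4 (2E,6R,7R,10E)-6,7-epoxy-3,7,11-trimethyl-12-oxododeca-2,10-dien-1-yl acetate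
Conditions: D-fructose-derived Shi ketone (0.3 equiv), Oxone, K2CO3, Bu4NHSO4, MeCN/DMM/aq. borate–EDTA buffer (pH 10.5), 0 °C
Reagents that add atoms: potassium peroxymonosulfate (Oxone), [K+].[O-]S(=O)(=O)OO
Why: Shi asymmetric epoxidation through a spiro dioxirane transition state; C2=C3 is deactivated by the allylic acetate and C10=C11 by the conjugated aldehyde, so the electrophilic dioxirane should take the isolated C6=C7 alkene, and the D-fructose-derived ketone gives the (R,R)-epoxide from (E)-trisubstituted alkenes (C7 and C8 of the target).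

Step 4
Reactants: 4 (2E,6R,7R,10E)-6,7-epoxy-3,7,11-trimethyl-12-oxododeca-2,10-dien-1-yl acetate
Product: 5 (2E,6R,7R,10E)-6,7-epoxy-3,7,11-trimethyltrideca-2,10,12-trien-1-yl acetate
Conditions: Ph3PCH3Br, KHMDS, THF, −78 → 0 °C
Reagents that add atoms: methyltriphenylphosphonium bromide, C[P+](c1ccccc1)(c1ccccc1)c1ccccc1.[Br-] (CH2 through its ylide)
Why: Wittig methylenation of the α-methyl enal gives the terminal 1,3-diene and brings in C14; at low temperature the aldehyde reacts well before the acetate or the epoxide.

Step 5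
Reactants: 5 (2E,6R,7R,10E)-6,7-epoxy-3,7,11-trimethyltrideca-2,10,12-trien-1-yl acetate
Product: 6 (2E,6R,7R,10E)-6,7-epoxy-3,7,11-trimethyltrideca-2,10,12-trien-1-ol
Conditions: K2CO3 (0.2 equiv), MeOH, 0 °C → rt
Reagents that add atoms: none
Why: base-catalysed transesterification removes the acetate; the trisubstituted epoxide and the diene are inert to methanolic carbonate at this temperature.

Step 6
Reactants: 6 (2E,6R,7R,10E)-6,7-epoxy-3,7,11-trimethyltrideca-2,10,12-trien-1-ol
Product: 7 (2E,6R,7R,10E)-6,7-epoxy-3,7,11-trimethyltrideca-2,10,12-trienal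
Conditions: activated MnO2, CH2Cl2, rt
Reagents that add atoms: none
Why: neutral MnO2 oxidation of the primary allylic alcohol gives the (2E)-enal without isomerising the 2,3-alkene or affecting epoxide and diene.

Step 7
Reactants: 8 1,3-dihydroxyacetone dimer
Product: 9 1,3-bis(tert-butyldimethylsilyloxy)propan-2-one
Conditions: TBSCl, imidazole, DMF, 0 °C → rt
Reagents that add atoms: tert-butyldimethylsilyl chloride, CC(C)(C)[Si](C)(C)Cl
Why: the dimer dissociates to monomeric dihydroxyacetone in DMF–imidazole and both primary hydroxyls are silylated (standard silyl ether formation).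

Step 8
Reactants: 9 1,3-bis(tert-butyldimethylsilyloxy)propan-2-one
Product: 10 1,1-dibromo-3-(tert-butyldimethylsilyloxy)-2-[(tert-butyldimethylsilyloxy)methyl]prop-1-ene
Conditions: CBr4, PPh3, CH2Cl2, 0 °C → rt
Reagents that add atoms: carbon tetrabromide, BrC(Br)(Br)Br
Why: Ramirez gem-dibromo-olefination (first stage of the Corey–Fuchs sequence) of a ketone activated by two α-oxygens; the ketone is C2v-symmetric, so one product forms and its two bromines are equivalent.

Step 9
Reactants: 10 1,1-dibromo-3-(tert-butyldimethylsilyloxy)-2-[(tert-butyldimethylsilyloxy)methyl]prop-1-ene; 7 (2E,6R,7R,10E)-6,7-epoxy-3,7,11-trimethyltrideca-2,10,12-trienal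
Product: 12 (2RS,3E,7R,8R,11E)-1-bromo-7,8-epoxy-16,17-bis(tert-butyldimethylsilyloxy)-1,14-secocembra-1(15),3,11,13-tetraen-2-ol, via bromolithio carbenoid 11 (not isolated)
Conditions: 10 (1.3 equiv), n-BuLi (1.3 equiv), THF/Et2O, −110 °C; then 7, −110 → −78 °C; aq. NH4Cl
Reagents that add atoms: none
Why: bromine–lithium exchange at either equivalent bromine gives the same α-bromoalkenyllithium (Köbrich-type carbenoid), which at −110 °C adds 1,2 to the β,β-disubstituted enal before α-elimination and faster than it attacks the epoxide; C2 is formed without control here and is corrected in steps 10 and 11.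

Step 10
Reactants: 12 (2RS,3E,7R,8R,11E)-1-bromo-7,8-epoxy-16,17-bis(tert-butyldimethylsilyloxy)-1,14-secocembra-1(15),3,11,13-tetraen-2-ol
Product: 13 (3E,7R,8R,11E)-1-bromo-7,8-epoxy-16,17-bis(tert-butyldimethylsilyloxy)-1,14-secocembra-1(15),3,11,13-tetraen-2-one
Conditions: Dess–Martin periodinane, NaHCO3, CH2Cl2, 0 °C → rt
Reagents that add atoms: none
Why: buffered Dess–Martin oxidation converts both C2 epimers into one cross-conjugated dienone without acid that could open the epoxide.

Step 11
Reactants: 13 (3E,7R,8R,11E)-1-bromo-7,8-epoxy-16,17-bis(tert-butyldimethylsilyloxy)-1,14-secocembra-1(15),3,11,13-tetraen-2-one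
Product: 14 (2R,3E,7R,8R,11E)-1-bromo-7,8-epoxy-16,17-bis(tert-butyldimethylsilyloxy)-1,14-secocembra-1(15),3,11,13-tetraen-2-ol
Conditions: (S)-2-methyl-CBS-oxazaborolidine (0.5 equiv), catecholborane, toluene, −78 °C; MeOH, then aq. NaOH
Reagents that add atoms: none
Why: Corey–Bakshi–Shibata reduction; the twisted, tetrasubstituted α-bromoalkenyl group should act as the large substituent and the planar C3=C4 alkenyl as the small one (as in α-bromo enones), so the (S)-catalyst should give the (2R)-alcohol; catecholborane does not hydroborate the diene at −78 °C.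

Step 12
Reactants: 14 (2R,3E,7R,8R,11E)-1-bromo-7,8-epoxy-16,17-bis(tert-butyldimethylsilyloxy)-1,14-secocembra-1(15),3,11,13-tetraen-2-ol
Product: 15 (2R,3E,7R,8R,11E)-1-bromo-7,8-epoxy-2-(triethylsilyloxy)-16,17-bis(tert-butyldimethylsilyloxy)-1,14-secocembra-1(15),3,11,13-tetraene
Conditions: TESCl, imidazole, DMAP (cat.), CH2Cl2, 0 °C → rt
Reagents that add atoms: chlorotriethylsilane, CC[Si](Cl)(CC)CC
Why: silylation of the hindered secondary alcohol with the small TES group keeps the hydroxyl out of borinate and palladium alkoxide chemistry in step 13; it is removed together with the TBS groups in step 14.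

Step 13
Reactants: 15 (2R,3E,7R,8R,11E)-1-bromo-7,8-epoxy-2-(triethylsilyloxy)-16,17-bis(tert-butyldimethylsilyloxy)-1,14-secocembra-1(15),3,11,13-tetraene
Product: 17 (2R,3E,7R,8R,11E)-7,8-epoxy-2-(triethylsilyloxy)-16,17-bis(tert-butyldimethylsilyloxy)cembra-1(15),3,11-triene, via B-alkyl-9-BBN 16 (not isolated)
Conditions: 9-BBN dimer, THF, 0 °C → rt; then slow addition to Pd(dppf)Cl2·CH2Cl2 (0.2 equiv), AsPh3 (0.4 equiv), Cs2CO3, DMF/THF/H2O, 50 °C, final concentration about 1 mM
Reagents that add atoms: none
Why: 9-BBN adds anti-Markovnikov to the only monosubstituted alkene, the terminal vinyl group of the diene, and puts boron on C14; the trisubstituted alkenes, the bromoalkene and the epoxide do not react. Pd(0) then inserts into the C1–Br bond, the base-activated borinate transfers the primary alkyl group, and reductive elimination forms the C14–C1 bond (intramolecular B-alkyl Suzuki–Miyaura coupling). The closest known reaction type is the B-alkyl Suzuki macrocyclisation used for 12- to 20-membered carbocycles and macrolides. The 14-membered ring is closed by C(sp3)–C(sp2) bond formation, with the C1=C15 alkene left exocyclic to the new ring. No stereocentre is created, and the tetrasubstituted alkene has no geometry to control because C15 still bears two identical CH2OTBS groups; this symmetry is the feature the plan rests on. The step needs chemoselective hydroboration, secured by the single terminal alkene, and ring closure in preference to oligomerisation, secured by slow addition at high dilution. The wide-bite-angle dppf ligand with AsPh3 is chosen to speed reductive elimination over β-hydride elimination of the alkylpalladium.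

Step 14
Reactants: 17 (2R,3E,7R,8R,11E)-7,8-epoxy-2-(triethylsilyloxy)-16,17-bis(tert-butyldimethylsilyloxy)cembra-1(15),3,11-triene
Product: 18 (2R,3E,7R,8R,11E)-7,8-epoxycembra-1(15),3,11-triene-2,16,17-triol
Conditions: TBAF, THF, 0 °C → rt; aq. NH4Cl
Reagents that add atoms: none
Why: fluoride cleaves the TES and both TBS ethers in one operation; the epoxide, the alkenes and the bis-allylic alcohol are stable to TBAF.

Step 15
Reactants: 18 (2R,3E,7R,8R,11E)-7,8-epoxycembra-1(15),3,11-triene-2,16,17-triol
Product: 21 lobophynin B, via bis-mesylate 19 (not isolated), via dihydrofuranylmethyl mesylate 20 (not isolated)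
Conditions: Ms2O (2.2 equiv), i-Pr2NEt, CH2Cl2, −40 → 0 °C; then CsOAc, 18-crown-6 (cat.), MeCN, rt
Reagents that add atoms: cesium acetate, CC(=O)[O-].[Cs+]
Why: the two primary allylic hydroxyls are sulfonylated faster than the hindered secondary one; the C2 hydroxyl then displaces the only mesylate it can reach, the arm cis to C2 (5-exo-tet Williamson closure, no bond to C2 broken, so 2R is retained), and acetate substitutes the remaining primary allylic mesylate by SN2, so either order of sulfonylation leads to the same product.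

## Compound list

1 | (2E,6E)-farnesyl acetate | CC(C)=CCC/C(C)=C/CC/C(C)=C/COC(C)=O | starting material
2 | (2E,6E,10E)-12-hydroxy-3,7,11-trimethyldodeca-2,6,10-trien-1-yl acetate | OC/C(C)=C/CC/C(C)=C/CC/C(C)=C/COC(C)=O | intermediate
3 | (2E,6E,10E)-3,7,11-trimethyl-12-oxododeca-2,6,10-trien-1-yl acetate | O=C/C(C)=C/CC/C(C)=C/CC/C(C)=C/COC(C)=O | intermediate
4 | (2E,6R,7R,10E)-6,7-epoxy-3,7,11-trimethyl-12-oxododeca-2,10-dien-1-yl acetate | O=C/C(C)=C/CC[C@@]1(C)O[C@@H]1CC/C(C)=C/COC(C)=O | intermediate
5 | (2E,6R,7R,10E)-6,7-epoxy-3,7,11-trimethyltrideca-2,10,12-trien-1-yl acetate | C=C/C(C)=C/CC[C@@]1(C)O[C@@H]1CC/C(C)=C/COC(C)=O | intermediate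
6 | (2E,6R,7R,10E)-6,7-epoxy-3,7,11-trimethyltrideca-2,10,12-trien-1-ol | C=C/C(C)=C/CC[C@@]1(C)O[C@@H]1CC/C(C)=C/CO | intermediate
7 | (2E,6R,7R,10E)-6,7-epoxy-3,7,11-trimethyltrideca-2,10,12-trienal | C=C/C(C)=C/CC[C@@]1(C)O[C@@H]1CC/C(C)=C/C=O | intermediate
8 | 1,3-dihydroxyacetone dimer (2,5-bis(hydroxymethyl)-1,4-dioxane-2,5-diol) | OCC1(O)COC(O)(CO)CO1 | starting material
9 | 1,3-bis(tert-butyldimethylsilyloxy)propan-2-one | CC(C)(C)[Si](C)(C)OCC(=O)CO[Si](C)(C)C(C)(C)C | intermediate
10 | 1,1-dibromo-3-(tert-butyldimethylsilyloxy)-2-[(tert-butyldimethylsilyloxy)methyl]prop-1-ene | BrC(Br)=C(CO[Si](C)(C)C(C)(C)C)CO[Si](C)(C)C(C)(C)C | intermediate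
11 | 1-bromo-1-lithio-3-(tert-butyldimethylsilyloxy)-2-[(tert-butyldimethylsilyloxy)methyl]prop-1-ene | [Li]C(Br)=C(CO[Si](C)(C)C(C)(C)C)CO[Si](C)(C)C(C)(C)C | intermediate (not isolated)
12 | (2RS,3E,7R,8R,11E)-1-bromo-7,8-epoxy-16,17-bis(tert-butyldimethylsilyloxy)-1,14-secocembra-1(15),3,11,13-tetraen-2-ol (both C2 epimers) | C=C/C(C)=C/CC[C@@]1(C)O[C@@H]1CC/C(C)=C/C(O)C(Br)=C(CO[Si](C)(C)C(C)(C)C)CO[Si](C)(C)C(C)(C)C | intermediate
13 | (3E,7R,8R,11E)-1-bromo-7,8-epoxy-16,17-bis(tert-butyldimethylsilyloxy)-1,14-secocembra-1(15),3,11,13-tetraen-2-one | C=C/C(C)=C/CC[C@@]1(C)O[C@@H]1CC/C(C)=C/C(=O)C(Br)=C(CO[Si](C)(C)C(C)(C)C)CO[Si](C)(C)C(C)(C)C | intermediate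
14 | (2R,3E,7R,8R,11E)-1-bromo-7,8-epoxy-16,17-bis(tert-butyldimethylsilyloxy)-1,14-secocembra-1(15),3,11,13-tetraen-2-ol | C=C/C(C)=C/CC[C@@]1(C)O[C@@H]1CC/C(C)=C/[C@@H](O)C(Br)=C(CO[Si](C)(C)C(C)(C)C)CO[Si](C)(C)C(C)(C)C | intermediate
15 | (2R,3E,7R,8R,11E)-1-bromo-7,8-epoxy-2-(triethylsilyloxy)-16,17-bis(tert-butyldimethylsilyloxy)-1,14-secocembra-1(15),3,11,13-tetraene | C=C/C(C)=C/CC[C@@]1(C)O[C@@H]1CC/C(C)=C/[C@@H](O[Si](CC)(CC)CC)C(Br)=C(CO[Si](C)(C)C(C)(C)C)CO[Si](C)(C)C(C)(C)C | intermediate
16 | C14 B-alkyl-9-borabicyclo[3.3.1]nonane derived from 15 (boron on C14, C13 saturated) | B1(CC/C(C)=C/CC[C@@]3(C)O[C@@H]3CC/C(C)=C/[C@@H](O[Si](CC)(CC)CC)C(Br)=C(CO[Si](C)(C)C(C)(C)C)CO[Si](C)(C)C(C)(C)C)C2CCCC1CCC2 | intermediate (not isolated)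
17 | (2R,3E,7R,8R,11E)-7,8-epoxy-2-(triethylsilyloxy)-16,17-bis(tert-butyldimethylsilyloxy)cembra-1(15),3,11-triene | CC(C)(C)[Si](C)(C)OCC(CO[Si](C)(C)C(C)(C)C)=C1CC/C(C)=C/CC[C@@]2(C)O[C@@H]2CC/C(C)=C/[C@H]1O[Si](CC)(CC)CC | intermediate
18 | (2R,3E,7R,8R,11E)-7,8-epoxycembra-1(15),3,11-triene-2,16,17-triol | OCC(CO)=C1CC/C(C)=C/CC[C@@]2(C)O[C@@H]2CC/C(C)=C/[C@H]1O | intermediate
19 | (2R,3E,7R,8R,11E)-7,8-epoxy-2-hydroxycembra-1(15),3,11-triene-16,17-diyl bis(methanesulfonate) | CS(=O)(=O)OCC(COS(C)(=O)=O)=C1CC/C(C)=C/CC[C@@]2(C)O[C@@H]2CC/C(C)=C/[C@H]1O | intermediate (not isolated)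
20 | (2R,3E,7R,8R,11E)-2,16:7,8-diepoxycembra-1(15),3,11-trien-17-yl methanesulfonate | CS(=O)(=O)OCC1=C2CC/C(C)=C/CC[C@@]3(C)O[C@@H]3CC/C(C)=C/[C@H]2OC1 | intermediate (not isolated)
21 | lobophynin B, (2R,3E,7R,8R,11E)-2,16:7,8-diepoxycembra-1(15),3,11-trien-17-yl acetate | CC(=O)OCC1=C2CC/C(C)=C/CC[C@@]3(C)O[C@@H]3CC/C(C)=C/[C@H]2OC1 | target

## Step count and least certain steps

Total: 15 steps. Longest linear sequence: 13 steps (steps 1–6 and 9–15, from 1); steps 7–8 are the two-step branch to 10.

**Step 13 (key step).** Oxidative addition at the tetrasubstituted, doubly flanked bromoalkene may be slow. The alkylborane could then be lost by protodeboronation or β-hydride elimination, or couple intermolecularly to oligomers. Hydroboration of the diene could also leak to the internal position.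
Fallback, from 5 and 10, returning at 18: exchange the order of the two bond formations at C1 and close the ring by carbonyl addition. Diene 5 is hydroborated (9-BBN) and coupled intermolecularly with excess 10 to give the monobromide acetate F1. Methanolysis gives the allylic alcohol F2 and MnO2 the enal F3. A Nozaki–Hiyama–Kishi closure (CrCl2, cat. NiCl2) at C1–C2 gives the macrocyclic alcohol F4 as C2 epimers. Dess–Martin oxidation gives the macrocyclic dienone F5 and (S)-CBS reduction the (2R)-alcohol F6. TBAF then gives 18.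

**Step 3.** The electron-poor enal may not survive the oxidant (oxidation of the aldehyde or nucleophilic epoxidation of the enal by peroxymonosulfate at pH 10.5), and site selectivity against C2=C3 rests only on the acetate.
Fallback, from 2, returning at 4: carry C13 through the epoxidation as an ester instead of an aldehyde. Alcohol 2 is acylated with levulinic acid (DCC, DMAP) to the levulinate F7. Shi epoxidation, now with both outer alkenes deactivated by allylic esters, gives the epoxy levulinate F8. Hydrazine acetate removes the levulinate in the presence of the acetate to give the epoxy alcohol F9, and MnO2 gives 4.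

**Step 11.** Facial selectivity may be poor if the catalyst does not distinguish the two alkenyl substituents clearly enough. Conjugate or over-reduction is unlikely at −78 °C.
Fallback, from 12, returning at 14: resolve instead of reducing asymmetrically. The epimer mixture 12 (from step 9, or by Luche reduction of 13) is esterified with (R)-O-methylmandelic acid (DCC, DMAP). The ester of the (2R)-alcohol, F10, is separated by chromatography from its C2 epimer F11, and methanolysis (K2CO3, MeOH) of F10 gives 14. F11 can be recycled by methanolysis and re-oxidation to 13.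

**Step 15.** Sulfonylation of the secondary bis-allylic hydroxyl would lead to ionisation at C2 and loss of configuration. Acetate could also displace the cis mesylate before the ring has closed.
Fallback, from 18, returning at 21: separate ring closure from acetate introduction. Mitsunobu cyclodehydration of 18 (PPh3, DIAD), in which a primary hydroxyl is activated and the C2 hydroxyl acts as nucleophile, gives 17-O-deacetyl-lobophynin B F12. Acetylation (Ac2O, pyridine, DMAP) gives 21.

## Further compounds

F1 | step 13 | (3E,7R,8R,11E)-1-bromo-7,8-epoxy-16,17-bis(tert-butyldimethylsilyloxy)-1,2-secocembra-1(15),3,11-trien-2-yl acetate | BrC(=C(CO[Si](C)(C)C(C)(C)C)CO[Si](C)(C)C(C)(C)C)CC/C(C)=C/CC[C@@]1(C)O[C@@H]1CC/C(C)=C/COC(C)=O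
F2 | step 13 | (3E,7R,8R,11E)-1-bromo-7,8-epoxy-16,17-bis(tert-butyldimethylsilyloxy)-1,2-secocembra-1(15),3,11-trien-2-ol | BrC(=C(CO[Si](C)(C)C(C)(C)C)CO[Si](C)(C)C(C)(C)C)CC/C(C)=C/CC[C@@]1(C)O[C@@H]1CC/C(C)=C/CO
F3 | step 13 | (3E,7R,8R,11E)-1-bromo-7,8-epoxy-16,17-bis(tert-butyldimethylsilyloxy)-1,2-secocembra-1(15),3,11-trien-2-al | BrC(=C(CO[Si](C)(C)C(C)(C)C)CO[Si](C)(C)C(C)(C)C)CC/C(C)=C/CC[C@@]1(C)O[C@@H]1CC/C(C)=C/C=O
F4 | step 13 | (2RS,3E,7R,8R,11E)-7,8-epoxy-16,17-bis(tert-butyldimethylsilyloxy)cembra-1(15),3,11-trien-2-ol (both C2 epimers) | CC(C)(C)[Si](C)(C)OCC(CO[Si](C)(C)C(C)(C)C)=C1CC/C(C)=C/CC[C@@]2(C)O[C@@H]2CC/C(C)=C/C1O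
F5 | step 13 | (3E,7R,8R,11E)-7,8-epoxy-16,17-bis(tert-butyldimethylsilyloxy)cembra-1(15),3,11-trien-2-one | CC(C)(C)[Si](C)(C)OCC(CO[Si](C)(C)C(C)(C)C)=C1CC/C(C)=C/CC[C@@]2(C)O[C@@H]2CC/C(C)=C/C1=O
F6 | step 13 | (2R,3E,7R,8R,11E)-7,8-epoxy-16,17-bis(tert-butyldimethylsilyloxy)cembra-1(15),3,11-trien-2-ol | CC(C)(C)[Si](C)(C)OCC(CO[Si](C)(C)C(C)(C)C)=C1CC/C(C)=C/CC[C@@]2(C)O[C@@H]2CC/C(C)=C/[C@H]1O
F7 | step 3 | (2E,6E,10E)-12-acetoxy-2,6,10-trimethyldodeca-2,6,10-trien-1-yl 4-oxopentanoate | CC(=O)CCC(=O)OC/C(C)=C/CC/C(C)=C/CC/C(C)=C/COC(C)=O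
F8 | step 3 | (2E,6R,7R,10E)-12-acetoxy-6,7-epoxy-2,6,10-trimethyldodeca-2,10-dien-1-yl 4-oxopentanoate | CC(=O)CCC(=O)OC/C(C)=C/CC[C@@]1(C)O[C@@H]1CC/C(C)=C/COC(C)=O
F9 | step 3 | (2E,6R,7R,10E)-6,7-epoxy-12-hydroxy-3,7,11-trimethyldodeca-2,10-dien-1-yl acetate | OC/C(C)=C/CC[C@@]1(C)O[C@@H]1CC/C(C)=C/COC(C)=O
F10 | step 11 | (R)-O-methylmandelate of 14 (2R) | C=C/C(C)=C/CC[C@@]1(C)O[C@@H]1CC/C(C)=C/[C@@H](OC(=O)[C@H](OC)c1ccccc1)C(Br)=C(CO[Si](C)(C)C(C)(C)C)CO[Si](C)(C)C(C)(C)C
F11 | step 11 | (R)-O-methylmandelate of the C2 epimer of 14 (2S) | C=C/C(C)=C/CC[C@@]1(C)O[C@@H]1CC/C(C)=C/[C@H](OC(=O)[C@H](OC)c1ccccc1)C(Br)=C(CO[Si](C)(C)C(C)(C)C)CO[Si](C)(C)C(C)(C)C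
F12 | step 15 | 17-O-deacetyl-lobophynin B, (2R,3E,7R,8R,11E)-2,16:7,8-diepoxycembra-1(15),3,11-trien-17-ol | OCC1=C2CC/C(C)=C/CC[C@@]3(C)O[C@@H]3CC/C(C)=C/[C@H]2OC1
A1 | alternative 1 | (2R,3E,7R,8R,11E)-17-(tert-butyldimethylsilyloxy)-7,8-epoxycembra-1(15),3,11-trien-16,2-olide (macrocyclic butenolide) | CC(C)(C)[Si](C)(C)OCC1=C2CC/C(C)=C/CC[C@@]3(C)O[C@@H]3CC/C(C)=C/[C@H]2OC1=O
A2 | alternative 1 | (2R,3E,7R,8R,11E)-17-(tert-butyldimethylsilyloxy)-7,8-epoxycembra-1(15),3,11-triene-2,16-diol (C16 cis to C2) | OC/C(CO[Si](C)(C)C(C)(C)C)=C1/CC/C(C)=C/CC[C@@]2(C)O[C@@H]2CC/C(C)=C/[C@H]1O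
A3 | alternative 2 | 17-membered propargyl allyl ether (O bridges C2 and C16, C1≡C15, 3E, 11E, 7R,8R-epoxide) | C1C#CCC/C(C)=C/CC[C@@]2(C)O[C@@H]2CC/C(C)=C/CO1
A4 | alternative 2 | (2R,3E,7R,8R,11E)-7,8-epoxy-17-norcembra-1(15),3,11,15-tetraen-2-ol (macrocyclic α-allenol) | C=C=C1CC/C(C)=C/CC[C@@]2(C)O[C@@H]2CC/C(C)=C/[C@H]1O
A5 | alternative 2 | methyl (2R,3E,7R,8R,11E)-2,16:7,8-diepoxycembra-1(15),3,11-trien-17-oate | COC(=O)C1=C2CC/C(C)=C/CC[C@@]3(C)O[C@@H]3CC/C(C)=C/[C@H]2OC1
A6 | alternative 3 | (2R,3E,7R,8R,11E)-7,8-epoxy-16,17-dinorcembra-1(15),3,11-trien-2-ol (1-methylene macrocycle) | C=C1CC/C(C)=C/CC[C@@]2(C)O[C@@H]2CC/C(C)=C/[C@H]1O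
A7 | alternative 3 | 2-(acetoxymethyl)allyl ether of A6 | C=C1CC/C(C)=C/CC[C@@]2(C)O[C@@H]2CC/C(C)=C/[C@H]1OCC(=C)COC(C)=O
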